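The route rests on cutting the ring-fusion bond C5–C10 of the trans-decalin (eremophilane numbering), which turns ring A into the six-membered lactone 12: C3 carries the lactone oxygen and a Z-tetrasubstituted alkene C4=C5, and C9/C10 form the ester. Its silyl ketene acetal undergoes an Ireland–Claisen ring contraction that forms C5–C10, closes ring A, and sets the C5 quaternary and C10 tertiary centres from the single CBS-made C3 carbinol. The step exploits the fact that the oxygenated C3 lies 1,4 to C10 across ring A, so a C9–O–C3 ester can deliver C10 to C5. A Felkin dithiane addition, a carbonyl-ene closure of ring B and an epoxide-based re-oxygenation of C3 complete the target.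

Key step: step 6

Remark: atoms are numbered as in eremophilane throughout (ring A = C1–C5 and C10; ring B = C5–C10; C14 on C5, C15 on C4, isopropenyl C11–C13 on C7), and β is the face of the angular C14 methyl. The target is the (3R,4R,5R,7S,9S,10R) isomer (3α- and 9α-acyloxy, 4β,5β-dimethyl, 7α-isopropenyl, 10α-H). Compounds 7, 18 and 26 are taken as commercial.

Step 1
Reactants: 1 methyl propiolate; 2 1-bromo-3-methylbut-2-ene (prenyl bromide)
Product: 3 methyl 6-methylhept-5-en-2-ynoate
Conditions: CuI (cat.), Bu4NI (cat.), K2CO3, DMF, rt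
Reagents that add atoms: none
Why: Copper-catalysed coupling of a terminal alkyne with an allylic halide: the copper acetylide of the acidic propiolate should displace bromide at the unhindered primary carbon of 2 (SN2, not SN2′) and give the skipped enyne ester.

Step 2
Reactants: 3 methyl 6-methylhept-5-en-2-ynoate
Product: 5 methyl (2Z)-2,3,6-trimethylhepta-2,5-dienoate, via lithium alkenyl(methyl)cuprate 4 (not isolated)
Conditions: Me2CuLi (from CuI, 2 MeLi), THF, −78 °C; then MeI, HMPA, −78 → −30 °C
Reagents that add atoms: lithium dimethylcuprate [Li+].C[Cu-]C; iodomethane CI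
Why: Syn-carbocupration of the ynoate (cuprate conjugate addition) followed by alkylation of the alkenylcuprate with MeI with retention: the two methyl groups end up cis, so the prenyl-bearing CH2 and the ester are cis (2Z).

Step 3
Reactants: 5 methyl (2Z)-2,3,6-trimethylhepta-2,5-dienoate
Product: 6 (2Z)-N-methoxy-N,2,3,6-tetramethylhepta-2,5-dienamide
Conditions: MeNH(OMe)·HCl, AlMe3, CH2Cl2, 0 → 40 °C
Reagents that add atoms: N,O-dimethylhydroxylamine hydrochloride CNOC.Cl
Why: Weinreb amide formation by aminolysis with the aluminium amide made from AlMe3 and the amine salt, which should attack even this hindered tetrasubstituted enoate without touching the alkene geometry.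

Step 4
Reactants: 6 (2Z)-N-methoxy-N,2,3,6-tetramethylhepta-2,5-dienamide; 7 4-bromo-1,1,1-trimethoxybutane
Product: 10 methyl (6Z)-6,7,10-trimethyl-5-oxoundeca-6,9-dienoate, via (4,4,4-trimethoxybutyl)magnesium bromide 8 (not isolated), via keto ortho ester 9 (not isolated)
Conditions: 7, Mg, THF, 40 °C; then 6, 0 °C → rt; then aq. citric acid, THF, rt
Reagents that add atoms: water O
Why: Weinreb ketone synthesis: Grignard reagent 8, an ester anion equivalent masked as an ortho ester, adds once to 6 through the stable magnesium chelate, and mild aqueous acid then converts only the ortho ester of 9 into the methyl ester.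

Step 5
Reactants: 10 methyl (6Z)-6,7,10-trimethyl-5-oxoundeca-6,9-dienoate
Product: 12 (6S)-6-[(2Z)-3,6-dimethylhepta-2,5-dien-2-yl]oxan-2-one, via hydroxy ester 11 (not isolated)
Conditions: (R)-Me-CBS (20 mol%), catecholborane, PhMe, −78 °C; MeOH; then PPTS (cat.), PhMe, 60 °C
Reagents that add atoms: none
Why: Corey–Bakshi–Shibata reduction: with the α-branched alkenyl group as the large substituent the (R)-catalyst should give the (5S)-carbinol 11 (catecholborane spares the alkenes and the ester), which lactonises under mild acid to the (6S)-δ-lactone.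

Step 6
Reactants: 12 (6S)-6-[(2Z)-3,6-dimethylhepta-2,5-dien-2-yl]oxan-2-one
Product: 15 [(1R,2S)-2,3-dimethyl-2-(3-methylbut-2-en-1-yl)cyclohex-3-en-1-yl]methanol, via silyl ketene acetal 13 (not isolated), via silyl ester 14 (not isolated)
Conditions: LDA, THF, −78 °C; TBSCl, HMPA, −78 °C → rt; PhMe, 110 °C; then LiAlH4, THF, 0 °C
Reagents that add atoms: none
Why: Deprotonation and O-silylation give the cyclic silyl ketene acetal 13, whose C10=C9(OSi)–O–C3–C4=C5 array undergoes a suprafacial [3,3]-sigmatropic shift (Ireland–Claisen; the closest precedent is the ring contraction of 6-alkenyl δ-lactone silyl enolates to cyclohex-3-enecarboxylic acids) that forms C5–C10 as C3–O breaks, and the silyl ester 14 is then reduced in the same pot by LiAlH4. Ring A closes as a six-membered carbocycle by contraction of the six-membered lactone: the C1–C2 tether holds the alkenyl group axially over the ketene acetal and forces the six reacting atoms into a boat (bicyclo[2.2.2]octene-like) transition state, with no chair alternative available. C10 is set because C5 can only add to the ketene acetal face that carries the alkenyl group, the face defined by the (S)-C3 carbinol centre (1,4-chirality transfer, C3 itself becoming sp2). C5 is set by the same facial constraint together with the Z geometry of C4=C5: the substituent cis to C3 (the prenyl CH2, C6) must lie over the C1–C2 bridge and ends trans to C9, while the methyl trans to C3 ends cis to C9, which is the relative configuration of a trans-decalin. The step needs O- rather than C-silylation and rearrangement rather than elimination or decomposition of the ketene acetal; TBSCl/HMPA trapping at −78 °C and the intramolecular shift at 110 °C should secure this, and the fully substituted C5 terminus is the accepted risk.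

Step 7
Reactants: 15 [(1R,2S)-2,3-dimethyl-2-(3-methylbut-2-en-1-yl)cyclohex-3-en-1-yl]methanol
Product: 16 (1R,2S)-2,3-dimethyl-2-(3-methylbut-2-en-1-yl)cyclohex-3-ene-1-carbaldehyde
Conditions: Dess–Martin periodinane, CH2Cl2, 0 °C → rt
Reagents that add atoms: none
Why: Dess–Martin oxidation of the primary alcohol under neutral conditions; the C10 centre α to the new aldehyde is already the thermodynamically preferred (equatorial) epimer and should be kept.

Step 8
Reactants: 16 (1R,2S)-2,3-dimethyl-2-(3-methylbut-2-en-1-yl)cyclohex-3-ene-1-carbaldehyde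
Product: 17 (S)-[(1R,2S)-2,3-dimethyl-2-(3-methylbut-2-en-1-yl)cyclohex-3-en-1-yl](1,3-dithian-2-yl)methanol
Conditions: 1,3-dithiane, n-BuLi, THF, −30 °C; then 16, −78 °C; H2O
Reagents that add atoms: 1,3-dithiane C1CSCSC1
Why: Corey–Seebach addition of 2-lithio-1,3-dithiane as a formyl anion equivalent supplies C8, and Felkin–Anh attack anti to the quaternary C5 on the α-chiral aldehyde should set C9 as (S), the configuration needed for the 9α-oxygen.

Step 9
Reactants: 17 (S)-[(1R,2S)-2,3-dimethyl-2-(3-methylbut-2-en-1-yl)cyclohex-3-en-1-yl](1,3-dithian-2-yl)methanol; 18 (2E)-3-methylpent-2-enoic acid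
Product: 20 (S)-[(1R,2S)-2,3-dimethyl-2-(3-methylbut-2-en-1-yl)cyclohex-3-en-1-yl](1,3-dithian-2-yl)methyl (2E)-3-methylpent-2-enoate, via mixed anhydride 19 (not isolated)
Conditions: 18, 2,4,6-Cl3C6H2COCl, Et3N, THF, rt; then 17, DMAP, PhMe, rt → 40 °C
Reagents that add atoms: none
Why: Yamaguchi esterification: the mixed anhydride 19 is attacked at the less hindered enoyl carbonyl by the secondary alcohol under DMAP catalysis, a method suited to a hindered carbinol and mild enough to keep the E-enoate geometry.

Step 10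
Reactants: 20 (S)-[(1R,2S)-2,3-dimethyl-2-(3-methylbut-2-en-1-yl)cyclohex-3-en-1-yl](1,3-dithian-2-yl)methyl (2E)-3-methylpent-2-enoate
Product: 21 (1S)-1-[(1R,2S)-2,3-dimethyl-2-(3-methylbut-2-en-1-yl)cyclohex-3-en-1-yl]-2-oxoethyl (2E)-3-methylpent-2-enoate
Conditions: PhI(OCOCF3)2, MeCN–H2O (9:1), 0 °C
Reagents that add atoms: water O
Why: Oxidative dethioacetalisation with a hypervalent iodine reagent (Stork–Zhao conditions), fast at 0 °C and compatible with the trisubstituted alkenes and the ester, should free the C8 aldehyde without epimerising C9.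

Step 11
Reactants: 21 (1S)-1-[(1R,2S)-2,3-dimethyl-2-(3-methylbut-2-en-1-yl)cyclohex-3-en-1-yl]-2-oxoethyl (2E)-3-methylpent-2-enoate
Product: 22 8β-hydroxy-9α-[(2E)-3-methylpent-2-enoyloxy]-10αH-eremophila-3,11-diene
Conditions: Me2AlCl, CH2Cl2, −78 → −30 °C; cold dil. HCl
Reagents that add atoms: none
Why: Type I intramolecular carbonyl-ene reaction (citronellal-to-isopulegol type): the Me2AlCl-activated C8 aldehyde is attacked by C7 of the prenyl group through a chair in which ring A, the C9 acyloxy group and the developing isopropenyl group are equatorial, which closes ring B trans-fused and should set C7 (isopropenyl α) and C8 (hydroxyl β).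

Step 12
Reactants: 22 8β-hydroxy-9α-[(2E)-3-methylpent-2-enoyloxy]-10αH-eremophila-3,11-diene
Product: 23 9α-[(2E)-3-methylpent-2-enoyloxy]-10αH-eremophila-3,11-dien-8-one
Conditions: Dess–Martin periodinane, CH2Cl2, rt
Reagents that add atoms: none
Why: Dess–Martin oxidation of the secondary C8 alcohol under neutral conditions that should avoid acyl migration from O9, epimerisation at C7/C9 and conjugation of the β,γ-unsaturated ketone.

Step 13
Reactants: 23 9α-[(2E)-3-methylpent-2-enoyloxy]-10αH-eremophila-3,11-dien-8-one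
Product: 24 3α,4α-epoxy-9α-[(2E)-3-methylpent-2-enoyloxy]-10αH-eremophil-11-en-8-one
Conditions: mCPBA (1.05 equiv), CH2Cl2, −10 → 0 °C
Reagents that add atoms: 3-chloroperoxybenzoic acid OOC(=O)c1cccc(Cl)c1
Why: Prilezhaev epoxidation: the trisubstituted C3=C4 bond is more nucleophilic than the 1,1-disubstituted isopropenyl group next to the C8 carbonyl and than the enoate, and the peracid should add from the α-face, anti to the axial C5 methyl.

Step 14
Reactants: 24 3α,4α-epoxy-9α-[(2E)-3-methylpent-2-enoyloxy]-10αH-eremophil-11-en-8-one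
Product: 25 3α-hydroxy-9α-[(2E)-3-methylpent-2-enoyloxy]-10αH-eremophil-11-en-8-one
Conditions: Cp2TiCl2, Mn, THF, rt; then 24, H2O, rt; dil. HCl
Reagents that add atoms: none
Why: Titanocene(III)-mediated reductive epoxide opening (Nugent–RajanBabu/Gansäuer type, anti-Markovnikov): homolysis gives the tertiary C4 radical and keeps the C3–O bond, and H-atom transfer from the Cp2TiCl–water complex to the axial α-face of C4, away from the axial C5 methyl, should leave the C4 methyl equatorial (β) and the C3 hydroxyl α.

Step 15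
Reactants: 25 3α-hydroxy-9α-[(2E)-3-methylpent-2-enoyloxy]-10αH-eremophil-11-en-8-one; 26 angelic acid ((2Z)-2-methylbut-2-enoic acid)
Product: 28 3α-[(2Z)-2-methylbut-2-enoyloxy]-9α-[(2E)-3-methylpent-2-enoyloxy]-10αH-eremophil-11-en-8-one (CNP0301161.1), via mixed anhydride 27 (not isolated)
Conditions: 26, 2,4,6-Cl3C6H2COCl, Et3N, PhMe, rt; then 25, PhMe, 75 °C
Reagents that add atoms: none
Why: Yamaguchi-type acylation with the preformed mixed anhydride 27 in the absence of DMAP, the established way to transfer an angeloyl group without Z→E isomerisation to the tiglate, the equatorial 3α-hydroxyl being the only free alcohol.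

Compound list
1 | methyl propiolate | C#CC(=O)OC | starting material
2 | 1-bromo-3-methylbut-2-ene (prenyl bromide) | CC(C)=CCBr | starting material
3 | methyl 6-methylhept-5-en-2-ynoate | COC(=O)C#CCC=C(C)C | intermediate
4 | lithium methyl[(2E)-1-methoxy-3,6-dimethyl-1-oxohepta-2,5-dien-2-yl]cuprate | [Li+].COC(=O)/C([Cu-]C)=C(/C)CC=C(C)C | intermediate
5 | methyl (2Z)-2,3,6-trimethylhepta-2,5-dienoate | COC(=O)/C(C)=C(/C)CC=C(C)C | intermediate
6 | (2Z)-N-methoxy-N,2,3,6-tetramethylhepta-2,5-dienamide | CON(C)C(=O)/C(C)=C(/C)CC=C(C)C | intermediate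
7 | 4-bromo-1,1,1-trimethoxybutane | COC(CCCBr)(OC)OC | starting material
8 | (4,4,4-trimethoxybutyl)magnesium bromide | COC(CCC[Mg]Br)(OC)OC | intermediate
9 | (5Z)-11,11,11-trimethoxy-2,5,6-trimethylundeca-2,5-dien-7-one | COC(CCCC(=O)/C(C)=C(/C)CC=C(C)C)(OC)OC | intermediate
10 | methyl (6Z)-6,7,10-trimethyl-5-oxoundeca-6,9-dienoate | COC(=O)CCCC(=O)/C(C)=C(/C)CC=C(C)C | intermediate
11 | methyl (5S,6Z)-5-hydroxy-6,7,10-trimethylundeca-6,9-dienoate | COC(=O)CCC[C@H](O)/C(C)=C(/C)CC=C(C)C | intermediate
12 | (6S)-6-[(2Z)-3,6-dimethylhepta-2,5-dien-2-yl]oxan-2-one | O=C1CCC[C@H](O1)/C(C)=C(/C)CC=C(C)C | intermediate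
13 | tert-butyl({(2S)-2-[(2Z)-3,6-dimethylhepta-2,5-dien-2-yl]-3,4-dihydro-2H-pyran-6-yl}oxy)dimethylsilane | CC(C)(C)[Si](C)(C)OC1=CCC[C@H](O1)/C(C)=C(/C)CC=C(C)C | intermediate
14 | tert-butyldimethylsilyl (1R,2S)-2,3-dimethyl-2-(3-methylbut-2-en-1-yl)cyclohex-3-ene-1-carboxylate | CC(C)=CC[C@]1(C)C(C)=CCC[C@H]1C(=O)O[Si](C)(C)C(C)(C)C | intermediate
15 | [(1R,2S)-2,3-dimethyl-2-(3-methylbut-2-en-1-yl)cyclohex-3-en-1-yl]methanol | CC(C)=CC[C@]1(C)C(C)=CCC[C@H]1CO | intermediate
16 | (1R,2S)-2,3-dimethyl-2-(3-methylbut-2-en-1-yl)cyclohex-3-ene-1-carbaldehyde | CC(C)=CC[C@]1(C)C(C)=CCC[C@H]1C=O | intermediate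
17 | (S)-[(1R,2S)-2,3-dimethyl-2-(3-methylbut-2-en-1-yl)cyclohex-3-en-1-yl](1,3-dithian-2-yl)methanol | CC(C)=CC[C@]1(C)C(C)=CCC[C@H]1[C@H](O)C2SCCCS2 | intermediate
18 | (2E)-3-methylpent-2-enoic acid | CC/C(C)=C/C(=O)O | starting material
19 | (2E)-3-methylpent-2-enoic 2,4,6-trichlorobenzoic anhydride | CC/C(C)=C/C(=O)OC(=O)c1c(Cl)cc(Cl)cc1Cl | intermediate
20 | (S)-[(1R,2S)-2,3-dimethyl-2-(3-methylbut-2-en-1-yl)cyclohex-3-en-1-yl](1,3-dithian-2-yl)methyl (2E)-3-methylpent-2-enoate | CC(C)=CC[C@]1(C)C(C)=CCC[C@H]1[C@H](OC(=O)/C=C(\C)CC)C2SCCCS2 | intermediate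
21 | (1S)-1-[(1R,2S)-2,3-dimethyl-2-(3-methylbut-2-en-1-yl)cyclohex-3-en-1-yl]-2-oxoethyl (2E)-3-methylpent-2-enoate | CC(C)=CC[C@]1(C)C(C)=CCC[C@H]1[C@H](OC(=O)/C=C(\C)CC)C=O | intermediate
22 | 8β-hydroxy-9α-[(2E)-3-methylpent-2-enoyloxy]-10αH-eremophila-3,11-diene | C=C(C)[C@@H]1C[C@]2(C)C(C)=CCC[C@H]2[C@H](OC(=O)/C=C(\C)CC)[C@H]1O | intermediate
23 | 9α-[(2E)-3-methylpent-2-enoyloxy]-10αH-eremophila-3,11-dien-8-one | C=C(C)[C@@H]1C[C@]2(C)C(C)=CCC[C@H]2[C@H](OC(=O)/C=C(\C)CC)C1=O | intermediate
24 | 3α,4α-epoxy-9α-[(2E)-3-methylpent-2-enoyloxy]-10αH-eremophil-11-en-8-one | C=C(C)[C@@H]1C[C@]2(C)[C@]3(C)O[C@@H]3CC[C@H]2[C@H](OC(=O)/C=C(\C)CC)C1=O | intermediate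
25 | 3α-hydroxy-9α-[(2E)-3-methylpent-2-enoyloxy]-10αH-eremophil-11-en-8-one | C=C(C)[C@@H]1C[C@]2(C)[C@@H](C)[C@H](O)CC[C@H]2[C@H](OC(=O)/C=C(\C)CC)C1=O | intermediate
26 | angelic acid, (2Z)-2-methylbut-2-enoic acid | C/C=C(/C)C(=O)O | starting material
27 | (2Z)-2-methylbut-2-enoic 2,4,6-trichlorobenzoic anhydride | C/C=C(/C)C(=O)OC(=O)c1c(Cl)cc(Cl)cc1Cl | intermediate
28 | CNP0301161.1, (3R,4R,5R,7S,9S,10R)-3-[(2Z)-2-methylbut-2-enoyloxy]-9-[(2E)-3-methylpent-2-enoyloxy]eremophil-11-en-8-one | C=C(C)[C@@H]1C[C@]2(C)[C@@H](C)[C@H](OC(=O)/C(C)=C\C)CC[C@H]2[C@H](OC(=O)/C=C(\C)CC)C1=O | target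

Total step count: 15. Longest linear sequence: 15 steps (1/2 → 28); 7, 18 and 26 enter as commercial materials.

Steps most likely to fail

Step 6. The fully substituted C5 terminus may slow the boat [3,3] shift enough that C-silylation, elimination or thermal decomposition of the ketene acetal competes. The fallback keeps the same bond-forming event but moves it to a neutral, thermally robust enol ether. It sets out from 12: DIBAL-H reduction (CH2Cl2, −78 °C) should give the lactol (6S)-6-[(2Z)-3,6-dimethylhepta-2,5-dien-2-yl]oxan-2-ol F1, and dehydration (MsCl, Et3N, 0 °C → reflux) the enol ether (2S)-2-[(2Z)-3,6-dimethylhepta-2,5-dien-2-yl]-3,4-dihydro-2H-pyran F2. Thermal Claisen rearrangement of F2 (Büchi-type, sealed tube, PhMe, 200–220 °C) through the same tether-enforced boat should then give aldehyde 16 directly, where the fallback comes back to the route.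

Step 14. Hydrogen-atom delivery to the C4 radical may occur from the wrong face, the radical may be trapped and eliminate to the allylic alcohol, or Ti(III) may reduce the α-acyloxy ketone. The fallback replaces the radical opening by an ionic sequence and sets out from 24. Lewis-acid Meinwald rearrangement (LiClO4, PhH, reflux; 1,2-hydride shift, then brief DBU equilibration of C4 to the equatorial methyl) should give 9α-[(2E)-3-methylpent-2-enoyloxy]-10αH-eremophil-11-ene-3,8-dione F3. L-selectride (THF, −78 °C) should reduce the less hindered C3 carbonyl from the α-face, since the β-face is blocked by the axial C5 methyl, to the axial alcohol 3β-hydroxy-9α-[(2E)-3-methylpent-2-enoyloxy]-10αH-eremophil-11-en-8-one F4. Mitsunobu esterification of F4 with angelic acid 26 (PPh3, DIAD, PhMe, 0 °C → rt) inverts C3 and should give 28, where the fallback comes back to the route.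

Step 2. The alkenylcopper intermediate may equilibrate through its allenoate form before the slow alkylation with MeI, which would scramble the alkene geometry. The fallback separates trapping from C–C bond formation and sets out from 3. Me2CuLi addition at −78 °C followed by iodine (fast, retentive trapping) should give methyl (2E)-2-iodo-3,6-dimethylhepta-2,5-dienoate F5. Stereoretentive Negishi methylation of F5 (MeZnCl, Pd(PPh3)4, THF, rt) then gives 5, where the fallback comes back to the route.

Further compounds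
F1 | step 6 | (6S)-6-[(2Z)-3,6-dimethylhepta-2,5-dien-2-yl]oxan-2-ol (anomeric mixture) | OC1CCC[C@H](O1)/C(C)=C(/C)CC=C(C)C
F2 | step 6 | (2S)-2-[(2Z)-3,6-dimethylhepta-2,5-dien-2-yl]-3,4-dihydro-2H-pyran | C1=CCC[C@H](O1)/C(C)=C(/C)CC=C(C)C
F3 | step 14 | 9α-[(2E)-3-methylpent-2-enoyloxy]-10αH-eremophil-11-ene-3,8-dione | C=C(C)[C@@H]1C[C@]2(C)[C@@H](C)C(=O)CC[C@H]2[C@H](OC(=O)/C=C(\C)CC)C1=O
F4 | step 14 | 3β-hydroxy-9α-[(2E)-3-methylpent-2-enoyloxy]-10αH-eremophil-11-en-8-one | C=C(C)[C@@H]1C[C@]2(C)[C@@H](C)[C@@H](O)CC[C@H]2[C@H](OC(=O)/C=C(\C)CC)C1=O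
F5 | step 2 | methyl (2E)-2-iodo-3,6-dimethylhepta-2,5-dienoate | COC(=O)/C(I)=C(/C)CC=C(C)C
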